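**Retrosynthetic overview**
1. The spiro-tetrahydrofuran is closed last: 5-exo oxa-Michael addition of the C13 hydroxyl to the quinone, which comes from a 2,5-dimethoxyphenyl group by oxidative demethylation.
2. Before that: the δ-lactone by attack of C20–O on a C19 auxiliary ester, C13–OH by hydration of a 13(16)-alkene, and removal of a temporary C3 ketone.
3. Rings A, B and C are made in one oxidative radical tricyclisation of an acyclic keto ester; the bonds form in the order C4–C5 (ring A), C10–C9 (ring B), C8–C14 (ring C).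
4. Enabling feature: rings A–C hide a head-to-tail polyprenyl chain. The alkenes C5=C10, C8=C9 and C13=C14 are each two CH2 groups apart and C4 lies five atoms from C5, so every ring closes 6-endo onto the CH carbon (C5, C9, C14). C4 is made oxidisable by the temporary C3 ketone beside the C19 ester, whose 8-phenylmenthyl group sets the absolute configuration.
5. The acyclic precursor comes from 1,4-dimethoxybenzene and farnesyl bromide: three-carbon degradation to a C5 aldehyde, vinyl addition, Johnson–Claisen rearrangement (fixes the C5=C10 geometry and brings in C20–O), then acylation of 8-phenylmenthyl propanoate.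

Key step: step 11

Numbering used (terpenoid convention): ring A = C1–C5, C10; ring B = C5–C10; ring C = C8, C9, C11–C14; C15 = CH2 between C14 and the six-membered carbocycle; C16 = CH3 on C13; C17 = CH3 on C8; C18 = CH3 on C4; C19 = carboxyl carbon on C4; C20 = CH2O on C10; arene/quinone carbons C1'–C6' (C1' bears C15); α = below, β = above the usual drawing.

Assumption: in the (1R,2S,5R)-8-phenylmenthyl keto ester the phenyl ring covers the face of the planar C4 radical that would lead to the enantiomeric series, so C5 adds to give 4α-CH3/4β-CO2R; if the sense were the opposite, the (1S,2R,5S) auxiliary would be used in the same route.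

**Step 1**
Reactants: 1 1,4-dimethoxybenzene; 2 (2E,6E)-farnesyl bromide
Product: 4 2-[(2E,6E)-3,7,11-trimethyldodeca-2,6,10-trienyl]-1,4-dimethoxybenzene, via 2,5-dimethoxyphenyllithium 3 (not isolated)
Conditions: n-BuLi, TMEDA, THF, 0 °C; then 2, −78 °C → rt
Reagents that add atoms: none
Why: Ortho-lithiation of 1 followed by SN2 alkylation of the aryllithium with the primary allylic bromide joins the arene to C15 without touching the E alkenes (no stereocentre formed).

**Step 2**
Reactants: 4
Product: 5 (6E,10E)-3-bromo-12-(2,5-dimethoxyphenyl)-2,6,10-trimethyldodeca-6,10-dien-2-ol (racemic)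
Conditions: NBS, THF/H2O, 0 °C
Reagents that add atoms: N-bromosuccinimide O=C1CCC(=O)N1Br; water O
Why: Electrophilic bromohydrin formation, selective for the terminal trisubstituted alkene of a polyprenyl chain in aqueous THF (bromonium opened by water at the tertiary carbon); the racemic CHBr centre is erased in step 4.

**Step 3**
Reactants: 5
Product: 6 2,2-dimethyl-3-[(3E,7E)-9-(2,5-dimethoxyphenyl)-3,7-dimethylnona-3,7-dienyl]oxirane (racemic)
Conditions: K2CO3, MeOH, rt
Reagents that add atoms: none
Why: Intramolecular Williamson etherification (the alkoxide displaces the vicinal bromide, SN2) gives the terminal epoxide.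

**Step 4**
Reactants: 6
Product: 7 (4E,8E)-10-(2,5-dimethoxyphenyl)-4,8-dimethyldeca-4,8-dienal
Conditions: H5IO6, THF/Et2O, 0 °C
Reagents that add atoms: none
Why: Periodic acid opens the epoxide and cleaves the resulting glycol (oxidative glycol cleavage), excising three carbons as acetone and leaving C5 as the aldehyde while the skipped E alkenes and the arene stay intact.

**Step 5**
Reactants: 8 2-bromoprop-2-en-1-ol
Product: 9 (2-bromoprop-2-enyloxy)(tert-butyl)diphenylsilane
Conditions: t-BuPh2SiCl, imidazole, CH2Cl2, rt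
Reagents that add atoms: tert-butyl(chloro)diphenylsilane CC(C)(C)[Si](Cl)(c1ccccc1)c1ccccc1
Why: O-Silylation of the primary alcohol installs a C20–O protecting group that survives organolithium, hot weak acid, acetic acid and radical conditions.

**Step 6**
Reactants: 9; 7
Product: 11 (6E,10E)-2-{[tert-butyl(diphenyl)silyl]oxymethyl}-12-(2,5-dimethoxyphenyl)-6,10-dimethyldodeca-1,6,10-trien-3-ol (racemic carbinol), via 2-lithioallyl silyl ether 10 (not isolated)
Conditions: t-BuLi (2 equiv), Et2O, −78 °C; then 7; H2O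
Reagents that add atoms: none
Why: Bromine–lithium exchange gives the vinyllithium, which adds 1,2 to the aldehyde (carbonyl addition) and joins C10, C1 and C20 to C5; the new carbinol centre is racemic and becomes sp2 in step 7.

**Step 7**
Reactants: 11
Product: 13 ethyl (4Z,8E,12E)-4-{[tert-butyl(diphenyl)silyl]oxymethyl}-14-(2,5-dimethoxyphenyl)-8,12-dimethyltetradeca-4,8,12-trienoate, via mixed ketene acetal 12 (not isolated)
Conditions: MeC(OEt)3, EtCO2H (cat.), xylene, 140 °C (−EtOH)
Reagents that add atoms: triethyl orthoacetate CC(OCC)(OCC)OCC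
Why: Johnson–Claisen rearrangement through a chair with the C6 chain equatorial should give the C5=C10 alkene with C6 trans to C1 (Z by the sequence rules) and adds C2 and C3 as the ester.

**Step 8**
Reactants: 13
Product: 14 (4Z,8E,12E)-4-{[tert-butyl(diphenyl)silyl]oxymethyl}-14-(2,5-dimethoxyphenyl)-N-methoxy-N,8,12-trimethyltetradeca-4,8,12-trienamide
Conditions: MeNH(OMe)·HCl, i-PrMgCl, THF, −20 °C
Reagents that add atoms: N,O-dimethylhydroxylamine hydrochloride CNOC.Cl
Why: Aminolysis of the ethyl ester by the chloromagnesium amide gives the Weinreb amide, an acyl donor that stops at the ketone stage.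

**Step 9**
Reactants: 15 (1R,2S,5R)-(−)-8-phenylmenthol
Product: 16 (1R,2S,5R)-8-phenylmenthyl propanoate
Conditions: EtCOCl, pyridine, DMAP (cat.), CH2Cl2, 0 °C → rt
Reagents that add atoms: propanoyl chloride CCC(=O)Cl
Why: DMAP-catalysed O-acylation of the secondary alcohol gives the ester that carries C4, C18 and C19, with the three auxiliary stereocentres untouched.

**Step 10**
Reactants: 16; 14
Product: 18 (1R,2S,5R)-8-phenylmenthyl (6Z,10E,14E)-6-{[tert-butyl(diphenyl)silyl]oxymethyl}-16-(2,5-dimethoxyphenyl)-2,10,14-trimethyl-3-oxohexadeca-6,10,14-trienoate (C2 epimers), via lithium ester enolate 17 (not isolated)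
Conditions: LiN(i-Pr)2, 16 (2 equiv), THF, −78 °C; then 14, −78 → −20 °C; 1 M HCl
Reagents that add atoms: none
Why: C-Acylation of the ester lithium enolate by the Weinreb amide (crossed Claisen-type condensation through a stable chelated adduct) gives the α-methyl β-keto ester; the C4 epimer mixture is of no consequence because C4 becomes a planar radical in step 11.

**Step 11**
Reactants: 18
Product: 19 (1R,2S,5R)-8-phenylmenthyl ester of the trans-anti-trans A/B/C tricycle with 3-oxo, 4α-CH3, 4β-CO2R, 10β-CH2OSi(t-Bu)Ph2, 8β-CH3, 13(16)-exocyclic methylene, 14β-CH2-(2,5-dimethoxyphenyl) and H-5, H-9, H-14 α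
Conditions: Mn(OAc)3·2H2O (2.2 equiv), Cu(OAc)2·H2O (0.5 equiv), degassed AcOH, 25 → 40 °C
Reagents that add atoms: none
Why: Mn(OAc)3 oxidises the enolised α-methyl β-keto ester to the electrophilic C4 radical, which adds to C5 (ring A), the tertiary C10 radical then adds to C9 (ring B), the tertiary C8 radical adds to C14 (ring C, the C8–C14 bond), and divalent copper finally oxidises the tertiary C13 radical to the less substituted 13(16)-alkene. The closest known reaction type is the manganese triacetate/copper diacetate oxidative free-radical polyene cyclisation of unsaturated β-keto esters, which is established for bi-, tri- and tetracyclisations and for 8-phenylmenthyl esters. All three rings close 6-endo-trig through chair-like transition states, because in each alkene the proximal carbon (C10, C8, C13) is the disubstituted one and attack at the CH carbon gives a tertiary radical. C4 is controlled by the auxiliary (C5 approaches the face of the planar radical away from the stacked phenyl ring, the C19 ester ending axial and β), and C5, C10, C9, C8 and C14 by the all-chair folding and the alkene geometries (C6 trans to C1 at C5=C10, C7 trans to C11 at C8=C9, C12 trans to C15 at C13=C14), which should give the trans-anti-trans array with H-5, H-9, H-14 α and C20, C17, C15 β. The step needs each ring closure to outrun oxidation of the C10 and C8 radicals by divalent copper, secured by the 1,5-spacing of the alkenes and a low stationary concentration of Cu(OAc)2, and it needs the arene to stay out, which holds because attack of the C13 radical on the ring would be a strained five-membered closure and the dimethoxyarene is not oxidised by Mn(OAc)3 at this temperature.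

**Step 12**
Reactants: 19
Product: 21 the 13α-hydroxy-13β-methyl analogue of 19 (tertiary alcohol in place of the 13(16)-alkene), via tertiary hydroperoxide 20 (not isolated)
Conditions: Mn(dpm)3 (10 mol %; dpm = dipivaloylmethanate), PhSiH3, O2 (1 atm), i-PrOH/CH2Cl2, 0 °C; then P(OEt)3
Reagents that add atoms: dioxygen O=O
Why: Mukaiyama hydration (hydrogen-atom transfer from a manganese hydride to C16, capture of the tertiary C13 radical by O2, reduction of the hydroperoxide by the phosphite); O2 should approach the α face, anti to the syn-axial C8 methyl (C17), which sets the equatorial 13α-oxygen and the axial 13β-methyl.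

**Step 13**
Reactants: 21
Product: 22 C3 p-toluenesulfonylhydrazone of 21
Conditions: TsNHNH2, EtOH, 70 °C
Reagents that add atoms: 4-methylbenzenesulfonohydrazide Cc1ccc(cc1)S(=O)(=O)NN
Why: Condensation of the C3 ketone with the sulfonyl hydrazide (hydrazone formation) under neutral conditions leaves the ester, the silyl ether and the tertiary alcohol untouched.

**Step 14**
Reactants: 22
Product: 23 the 3-deoxo analogue of 21 (C3 = CH2)
Conditions: catecholborane, CHCl3, 0 °C; then NaOAc·3H2O, 60 °C
Reagents that add atoms: none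
Why: Tosylhydrazone reduction with catecholborane followed by acetate-induced loss of sulfinate and dinitrogen (a mild Wolff–Kishner-type deoxygenation) turns C3 into CH2 without touching any stereocentre.

**Step 15**
Reactants: 23
Product: 25 19,20-lactone (C19(=O)–O–C20) of the tricycle with 13α-OH and 14β-CH2-(2,5-dimethoxyphenyl), via C20 hydroxy ester 24 (not isolated)
Conditions: Bu4NF, THF, 0 → 50 °C
Reagents that add atoms: none
Why: Fluoride desilylation frees the C20 alkoxide, which lies 1,3-diaxial to the C19 ester and closes the δ-lactone by intramolecular transesterification with expulsion of the auxiliary alkoxide; all stereocentres are retained.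

**Step 16**
Reactants: 25
Product: 26 2-substituted 1,4-benzoquinone: the lactone tricycle with 13α-OH and 14β-CH2-(3,6-dioxocyclohexa-1,4-dienyl)
Conditions: (NH4)2Ce(NO3)6 (2.5 equiv), MeCN/H2O, 0 °C
Reagents that add atoms: water O
Why: Oxidative demethylation of the 1,4-dimethoxyarene to the p-benzoquinone by tetravalent cerium (the quinone oxygens come from water) leaves the lactone and the tertiary alcohol untouched.

**Step 17**
Reactants: 26
Product: 27 CNP0290557.1 (target)
Conditions: camphorsulfonic acid (cat.), CH2Cl2, rt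
Reagents that add atoms: none
Why: Acid-catalysed intramolecular oxa-Michael addition of the 13α-hydroxyl to C1' (5-exo-trig; C1' is β to the C3' carbonyl and the better cation-stabilising position of the protonated quinone, which disfavours 6-endo addition at C2') followed by ketonisation at C2' gives the spiro enedione; the addition is reversible, so the spiro centre can equilibrate through 26 and should settle with the flat C6' carbonyl carbon on the β face beside the axial C16 methyl and the C2' methylene on the open α face beside H-14, as in 27.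

**Compound list**
1 | 1,4-dimethoxybenzene | COc1ccc(OC)cc1 | starting material
2 | (2E,6E)-farnesyl bromide | CC(C)=CCC/C(C)=C/CC/C(C)=C/CBr | starting material
3 | 2,5-dimethoxyphenyllithium | [Li]c1cc(OC)ccc1OC | intermediate
4 | 2-[(2E,6E)-3,7,11-trimethyldodeca-2,6,10-trienyl]-1,4-dimethoxybenzene | COc1ccc(OC)c(C/C=C(\C)CC/C=C(\C)CCC=C(C)C)c1 | intermediate
5 | terminal bromohydrin (Br on the secondary carbon, OH on the tertiary carbon; racemic) | COc1ccc(OC)c(C/C=C(\C)CC/C=C(\C)CCC(Br)C(C)(C)O)c1 | intermediate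
6 | terminal epoxide (racemic) | COc1ccc(OC)c(C/C=C(\C)CC/C=C(\C)CCC2OC2(C)C)c1 | intermediate
7 | (4E,8E)-10-(2,5-dimethoxyphenyl)-4,8-dimethyldeca-4,8-dienal | COc1ccc(OC)c(C/C=C(\C)CC/C=C(\C)CCC=O)c1 | intermediate
8 | 2-bromoprop-2-en-1-ol | OCC(Br)=C | starting material
9 | (2-bromoprop-2-enyloxy)(tert-butyl)diphenylsilane | C=C(Br)CO[Si](c1ccccc1)(c1ccccc1)C(C)(C)C | intermediate
10 | 3-[tert-butyl(diphenyl)silyl]oxyprop-1-en-2-yllithium | [Li]C(=C)CO[Si](c1ccccc1)(c1ccccc1)C(C)(C)C | intermediate
11 | allylic alcohol, C5 carbinol racemic, C10 bearing =CH2 and CH2OSi(t-Bu)Ph2 | COc1ccc(OC)c(C/C=C(\C)CC/C=C(\C)CCC(O)C(=C)CO[Si](c2ccccc2)(c2ccccc2)C(C)(C)C)c1 | intermediate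
12 | 1-ethoxyvinyl ether of 11 (mixed ketene acetal) | COc1ccc(OC)c(C/C=C(\C)CC/C=C(\C)CCC(OC(=C)OCC)C(=C)CO[Si](c2ccccc2)(c2ccccc2)C(C)(C)C)c1 | intermediate
13 | ethyl (4Z,8E,12E)-trienoate (Claisen product) | CCOC(=O)CC/C(CO[Si](c1ccccc1)(c1ccccc1)C(C)(C)C)=C/CC/C(C)=C/CC/C(C)=C/Cc1cc(OC)ccc1OC | intermediate
14 | Weinreb amide of the same acid | CON(C)C(=O)CC/C(CO[Si](c1ccccc1)(c1ccccc1)C(C)(C)C)=C/CC/C(C)=C/CC/C(C)=C/Cc1cc(OC)ccc1OC | intermediate
15 | (1R,2S,5R)-(−)-8-phenylmenthol | O[C@@H]1C[C@H](C)CC[C@H]1C(C)(C)c1ccccc1 | starting material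
16 | (1R,2S,5R)-8-phenylmenthyl propanoate | CCC(=O)O[C@@H]1C[C@H](C)CC[C@H]1C(C)(C)c1ccccc1 | intermediate
17 | lithium enolate of 16 | CC=C(O[Li])O[C@@H]1C[C@H](C)CC[C@H]1C(C)(C)c1ccccc1 | intermediate
18 | acyclic α-methyl β-keto ester (6Z,10E,14E; C4 epimers), cyclisation precursor | CC(C(=O)CC/C(CO[Si](c1ccccc1)(c1ccccc1)C(C)(C)C)=C/CC/C(C)=C/CC/C(C)=C/Cc1cc(OC)ccc1OC)C(=O)O[C@@H]1C[C@H](C)CC[C@H]1C(C)(C)c1ccccc1 | intermediate
19 | tricyclic keto ester: 3-oxo, 4α-CH3, 4β-CO2(8-phenylmenthyl), 10β-CH2OSi(t-Bu)Ph2, 8β-CH3, 13(16)-methylene, 14β-CH2Ar, H-5/H-9/H-14 α | C[C@@]12CC[C@@H]3[C@](CO[Si](c4ccccc4)(c4ccccc4)C(C)(C)C)(CCC(=O)[C@]3(C)C(=O)O[C@@H]4C[C@H](C)CC[C@H]4C(C)(C)c4ccccc4)[C@H]1CCC(=C)[C@H]2Cc1cc(OC)ccc1OC | intermediate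
20 | 13α-hydroperoxide (13β-CH3) | C[C@@]12CC[C@@H]3[C@](CO[Si](c4ccccc4)(c4ccccc4)C(C)(C)C)(CCC(=O)[C@]3(C)C(=O)O[C@@H]4C[C@H](C)CC[C@H]4C(C)(C)c4ccccc4)[C@H]1CC[C@](C)(OO)[C@H]2Cc1cc(OC)ccc1OC | intermediate
21 | 13α-alcohol (13β-CH3), 3-oxo | C[C@@]12CC[C@@H]3[C@](CO[Si](c4ccccc4)(c4ccccc4)C(C)(C)C)(CCC(=O)[C@]3(C)C(=O)O[C@@H]4C[C@H](C)CC[C@H]4C(C)(C)c4ccccc4)[C@H]1CC[C@](C)(O)[C@H]2Cc1cc(OC)ccc1OC | intermediate
22 | C3 tosylhydrazone of 21 | C[C@@]12CC[C@@H]3[C@](CO[Si](c4ccccc4)(c4ccccc4)C(C)(C)C)(CCC(=NNS(=O)(=O)c4ccc(C)cc4)[C@]3(C)C(=O)O[C@@H]4C[C@H](C)CC[C@H]4C(C)(C)c4ccccc4)[C@H]1CC[C@](C)(O)[C@H]2Cc1cc(OC)ccc1OC | intermediate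
23 | 3-deoxo ester (C3 = CH2) | C[C@@]12CC[C@@H]3[C@](CO[Si](c4ccccc4)(c4ccccc4)C(C)(C)C)(CCC[C@]3(C)C(=O)O[C@@H]4C[C@H](C)CC[C@H]4C(C)(C)c4ccccc4)[C@H]1CC[C@](C)(O)[C@H]2Cc1cc(OC)ccc1OC | intermediate
24 | C20 hydroxy ester (formed as its alkoxide) | C[C@@]12CC[C@@H]3[C@](CO)(CCC[C@]3(C)C(=O)O[C@@H]4C[C@H](C)CC[C@H]4C(C)(C)c4ccccc4)[C@H]1CC[C@](C)(O)[C@H]2Cc1cc(OC)ccc1OC | intermediate
25 | 19,20-lactone, 13α-OH, 14β-CH2-(2,5-dimethoxyphenyl) | C[C@@]12CC[C@@H]3[C@]4(CCC[C@]3(C)C(=O)OC4)[C@H]1CC[C@](C)(O)[C@H]2Cc1cc(OC)ccc1OC | intermediate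
26 | hydroxy quinone (19,20-lactone, 13α-OH, 14β-CH2-benzoquinonyl) | C[C@@]12CC[C@@H]3[C@]4(CCC[C@]3(C)C(=O)OC4)[C@H]1CC[C@](C)(O)[C@H]2CC1=CC(=O)C=CC1=O | intermediate
27 | CNP0290557.1 | C[C@@]12CC[C@@H]3[C@]4(CCC[C@]3(C)C(=O)OC4)[C@H]1CC[C@]1(C)O[C@]3(CC(=O)C=CC3=O)C[C@@H]21 | target

**Step count and risks**
Total step count: 17. Longest linear sequence: 15 steps (steps 1–4, 6–8, 10–17).

Most likely to fail:

1. Step 11 (key step). Process at risk: oxidation of the C10 or C8 radical by divalent copper before the next ring closes (premature termination of the cascade), and incomplete facial control by the auxiliary at C4; diastereomers from the latter are separated by chromatography at 19. The fallback sets out from 18 and comes back at 19. It splits the cascade into two known operations and changes the ring C closure from radical to cationic. With a higher Cu(OAc)2 loading the oxidation is run for two rings only, giving the bicyclic 8(17)-exocyclic alkene keto ester F1, which keeps the C13=C14 alkene. Ring C is then closed by a proton-initiated cationic cyclisation (SnCl4, CH2Cl2, −78 °C), the type known for labda-8(17),13-dienes: the C8 cation is attacked by C14 through a chair, and the C13 cation loses a proton to give 19 together with its Δ12 double-bond isomer F2, which gives the same C13 radical in step 12.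

2. Step 12. Process at risk: poor facial selectivity when the C13 radical captures O2 (axial against equatorial attack). The fallback sets out from 19 and comes back at 21. It fixes the C13–O bond by steric approach control on the intact alkene: m-CPBA, NaHCO3, CH2Cl2, 0 °C, should give the 13α,16-epoxide F3 from the face anti to the axial C8 methyl; LiI, AcOH, THF opens it at the primary carbon to the iodohydrin F4; Bu3SnH, AIBN, benzene, 80 °C, removes the iodine to give 21.

3. Step 13. Process at risk: failure of hydrazone formation at the C3 carbonyl, which is shielded by the quaternary C4 and its bulky ester. The fallback sets out from 21 and comes back at 23 by a Barton–McCombie deoxygenation: NaBH4, MeOH, 0 °C, gives the 3β-alcohol F5; 1,1'-thiocarbonyldiimidazole, DMAP, toluene, 90 °C, acylates only the secondary hydroxyl to the imidazolide F6; Bu3SnH, AIBN, toluene, 100 °C, gives 23.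

**Further compounds**
F1 | step 11 | bicyclic 8(17)-exocyclic alkene keto ester (rings A and B closed, C9 side chain with the C13=C14 E alkene and the arene) | C=C1CC[C@@H]2[C@](CO[Si](c3ccccc3)(c3ccccc3)C(C)(C)C)(CCC(=O)[C@]2(C)C(=O)O[C@@H]3C[C@H](C)CC[C@H]3C(C)(C)c3ccccc3)[C@H]1CC/C(C)=C/Cc1cc(OC)ccc1OC
F2 | step 11 | Δ12 double-bond isomer of 19 | C[C@@]12CC[C@@H]3[C@](CO[Si](c4ccccc4)(c4ccccc4)C(C)(C)C)(CCC(=O)[C@]3(C)C(=O)O[C@@H]4C[C@H](C)CC[C@H]4C(C)(C)c4ccccc4)[C@H]1CC=C(C)[C@H]2Cc1cc(OC)ccc1OC
F3 | step 12 | 13α,16-epoxide of 19 | C[C@@]12CC[C@@H]3[C@](CO[Si](c4ccccc4)(c4ccccc4)C(C)(C)C)(CCC(=O)[C@]3(C)C(=O)O[C@@H]4C[C@H](C)CC[C@H]4C(C)(C)c4ccccc4)[C@H]1CC[C@@]4(CO4)[C@H]2Cc1cc(OC)ccc1OC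
F4 | step 12 | 13α-hydroxy-16-iodide (iodohydrin) | C[C@@]12CC[C@@H]3[C@](CO[Si](c4ccccc4)(c4ccccc4)C(C)(C)C)(CCC(=O)[C@]3(C)C(=O)O[C@@H]4C[C@H](C)CC[C@H]4C(C)(C)c4ccccc4)[C@H]1CC[C@](CI)(O)[C@H]2Cc1cc(OC)ccc1OC
F5 | step 13 | 3β-alcohol of 21 | C[C@@]12CC[C@@H]3[C@](CO[Si](c4ccccc4)(c4ccccc4)C(C)(C)C)(CC[C@H](O)[C@]3(C)C(=O)O[C@@H]4C[C@H](C)CC[C@H]4C(C)(C)c4ccccc4)[C@H]1CC[C@](C)(O)[C@H]2Cc1cc(OC)ccc1OC
F6 | step 13 | 3β-O-(imidazol-1-ylthiocarbonyl) derivative of F5 | C[C@@]12CC[C@@H]3[C@](CO[Si](c4ccccc4)(c4ccccc4)C(C)(C)C)(CC[C@H](OC(=S)n4ccnc4)[C@]3(C)C(=O)O[C@@H]4C[C@H](C)CC[C@H]4C(C)(C)c4ccccc4)[C@H]1CC[C@](C)(O)[C@H]2Cc1cc(OC)ccc1OC
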